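**Retrosynthetic overview** (drimane numbering: ring A = C1–C5/C10, ring B = C5–C10, C11 = CH2O on C9, C12 = exocyclic CH2 on C8)
Late disconnections: C11–OAr (Mitsunobu etherification with umbelliferone), C8=C12 (Wittig on an 8-oxo-Δ6 enone made by allylic oxidation), C3–OH (axial alcohol from the C3 ketone with a bulky hydride).
Key disconnection C1–C10: ring A is closed onto ring B by a hydrogen-atom-transfer radical conjugate cyclisation of a monocyclic vinyl ketone.
Enabling feature: C10 is the methyl-bearing quaternary ring-fusion carbon between C5 and C9, so it can be carried as an exocyclic C10=CH2 on ring B and unveiled as a tertiary radical; C1 stands 1,3 to the C3 oxygen, so with C3 as ketone it is the β-carbon of a vinyl ketone held over C10 by the C4 gem-dimethyl tether.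
Precursor: C4–C5 by Ireland–Claisen rearrangement of a ring-B allylic isobutyrate (chirality transfer C7 → C5, alkene moves to C6=C7); C9–C11 by enolate alkylation; the one purchased stereocenter (C7 of a 4-silyloxycyclohexenone) relays to C9 and C5, which then set C10 and C3.
Ring order: ring B (purchased) → ring A (step 7); the coumarin is attached last.

Key step: step 7

Assumption: (S)-4-(tert-butyldimethylsilyloxy)cyclohex-2-en-1-one (1) is taken as a purchasable chiral building block; ClCH2OSi(iPr)3, isobutyric acid, Sn(CH=CH2)4 and umbelliferone are commercial.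

Step 1
Reactants: 1 (S)-4-(TBSO)cyclohex-2-en-1-one
Product: 3 (4S,6R)-4-(TBSO)-6-(TIPSOCH2)cyclohex-2-en-1-one, via lithium dienolate 2 (not isolated)
Conditions: LiN(iPr)2, THF, −78 °C; then ClCH2OSi(iPr)3, DMPU, −78 → −30 °C
Reagents that add atoms: chloromethyl triisopropylsilyl ether, ClCO[Si](C(C)C)(C(C)C)C(C)C
Why: Kinetic deprotonation gives the cross-conjugated α'-enolate, whose C-alkylation by the chloromethyl ether (enolate alkylation) should occur anti to the pseudoaxial silyloxy group, setting the new side-chain carbon (future C9) trans to the C–O bond.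

Step 2
Reactants: 3 (4S,6R)-4-(TBSO)-6-(TIPSOCH2)cyclohex-2-en-1-one
Product: 4 (4S,6R)-4-hydroxy-6-(TIPSOCH2)cyclohex-2-en-1-one
Conditions: HF·pyridine, pyridine, THF, 0 °C → rt
Reagents that add atoms: none
Why: Buffered fluoride desilylation should cleave the secondary tert-butyldimethylsilyl ether much faster than the primary triisopropylsilyl ether and leave the β-silyloxy ketone and both stereocenters untouched.

Step 3
Reactants: 4 (4S,6R)-4-hydroxy-6-(TIPSOCH2)cyclohex-2-en-1-one
Product: 5 (1R,5R)-4-oxo-5-(TIPSOCH2)cyclohex-2-en-1-yl 2-methylpropanoate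
Conditions: i-PrCO2H, PPh3, DIAD, THF, 0 °C → rt
Reagents that add atoms: 2-methylpropanoic acid, CC(C)C(=O)O
Why: Mitsunobu esterification displaces the alkoxyphosphonium ion by SN2, so the carbinol carbon is inverted and the ester comes to lie cis to the silyloxymethyl side chain, as the rearrangement in step 5 requires.

Step 4
Reactants: 5 (1R,5R)-4-oxo-5-(TIPSOCH2)cyclohex-2-en-1-yl 2-methylpropanoate
Product: 6 (1R,5S)-4-methylidene-5-(TIPSOCH2)cyclohex-2-en-1-yl 2-methylpropanoate
Conditions: Cp2Ti(μ-CH2)(μ-Cl)AlMe2 (Tebbe reagent), pyridine, THF/toluene, −40 → 0 °C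
Reagents that add atoms: Tebbe reagent, C[Al-]1(C)C[Ti](C2C=CC=C2)(C2C=CC=C2)[Cl+]1
Why: Tebbe methylenation is non-basic and much faster at a ketone than at an ester, so the enone carbonyl should become the exocyclic methylene (future C10=CH2) without epimerisation of the adjacent stereocenter or β-elimination.

Step 5
Reactants: 6 (1R,5S)-4-methylidene-5-(TIPSOCH2)cyclohex-2-en-1-yl 2-methylpropanoate
Product: 9 2-methyl-2-[(1R,5S)-6-methylidene-5-(TIPSOCH2)cyclohex-2-en-1-yl]propanoic acid, via silyl ketene acetal 7 (not isolated), via trimethylsilyl ester 8 (not isolated)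
Conditions: LiN(iPr)2, Me3SiCl, THF, −78 → 55 °C; then 1 M HCl, rt
Reagents that add atoms: none
Why: The Ireland–Claisen rearrangement is a suprafacial [3,3]-sigmatropic shift, so the CMe2CO2 unit is delivered to the ring carbon on the face the ester oxygen occupied (chirality transfer sets future C5, cis to the side chain on future C9) while the ring alkene moves to its final C6=C7 position.

Step 6
Reactants: 9 2-methyl-2-[(1R,5S)-6-methylidene-5-(TIPSOCH2)cyclohex-2-en-1-yl]propanoic acid
Product: 11 4-methyl-4-[(1R,5S)-6-methylidene-5-(TIPSOCH2)cyclohex-2-en-1-yl]pent-1-en-3-one, via dilithium gem-diolate 10 (not isolated)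
Conditions: CH2=CHLi (3 equiv, from Sn(CH=CH2)4 and MeLi), Et2O/THF, −78 → 0 °C; then inverse quench into cold aq NH4Cl
Reagents that add atoms: vinyllithium, [Li]C=C
Why: Addition of the organolithium to the lithium carboxylate should stop at the dilithium gem-diolate, which releases the vinyl ketone only on protonation (ketone synthesis from a carboxylic acid and an organolithium), and no stereocenter is touched.

Step 7
Reactants: 11 4-methyl-4-[(1R,5S)-6-methylidene-5-(TIPSOCH2)cyclohex-2-en-1-yl]pent-1-en-3-one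
Product: 12 (4aS,5S,8aR)-1,1,4a-trimethyl-5-(TIPSOCH2)-3,4,4a,5,6,8a-hexahydronaphthalen-2(1H)-one
Conditions: Fe(acac)3 (0.3 equiv), PhSiH3 (2.5 equiv), EtOH/(CH2OH)2 5:1, 0.01 M, 60 °C, argon
Reagents that add atoms: none
Why: Hydrogen-atom transfer from the iron hydride formed from Fe(acac)3 and PhSiH3 to the CH2 terminus of the exocyclic 1,1-disubstituted alkene gives the tertiary C10 radical, which adds to C1 of the vinyl ketone; the α-keto radical at C2 is reduced by divalent iron to the enolate and protonated by ethanol, which returns trivalent iron. The closest known reaction type is the iron-mediated reductive olefin–enone coupling (intramolecular radical conjugate addition), which forges quaternary carbons in ring closures. Ring A closes in the 6-endo-trig mode, the only one that attacks the enone β-carbon and leaves the new radical α to the C3 carbonyl. The new C10 stereocenter is controlled by C5: its bulky CMe2 tether sits equatorial on ring B and reaches the flattened C10 through a chair-like transition state from the face of the C5 hydrogen, so the new methyl should end axial, anti to H-5 (trans ring fusion) and cis to the equatorial C9 side chain. The step needs chemoselective hydrogen-atom transfer, secured because only the 1,1-disubstituted alkene gives a tertiary radical (the cis-disubstituted ring alkene and the electron-poor vinyl ketone accept the hydrogen atom far more slowly), and polarity matching of the nucleophilic tertiary radical with the enone.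

Step 8
Reactants: 12 (4aS,5S,8aR)-1,1,4a-trimethyl-5-(TIPSOCH2)-3,4,4a,5,6,8a-hexahydronaphthalen-2(1H)-one
Product: 14 triethyl{[(2R,4aS,5S,8aR)-1,1,4a-trimethyl-5-(TIPSOCH2)-1,2,3,4,4a,5,6,8a-octahydronaphthalen-2-yl]oxy}silane, via lithium 3α-alkoxide 13 (not isolated)
Conditions: LiBH(s-Bu)3, THF, −78 °C; then Et3SiOTf, 2,6-lutidine, −78 → 0 °C
Reagents that add atoms: triethylsilyl trifluoromethanesulfonate, CC[Si](CC)(CC)OS(=O)(=O)C(F)(F)F
Why: The bulky borohydride should deliver hydride along the equatorial trajectory of the ketone next to the gem-dimethyl group and give the axial 3α-alkoxide (substrate-controlled ketone reduction), which is silylated in the same flask so that the later oxidation cannot touch it.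

Step 9
Reactants: 14 triethyl{[(2R,4aS,5S,8aR)-1,1,4a-trimethyl-5-(TIPSOCH2)-1,2,3,4,4a,5,6,8a-octahydronaphthalen-2-yl]oxy}silane
Product: 15 (1S,4aR,6R,8aS)-5,5,8a-trimethyl-6-(TESO)-1-(TIPSOCH2)-4a,5,6,7,8,8a-hexahydronaphthalen-2(1H)-one
Conditions: Rh2(cap)4 (dirhodium tetrakis(caprolactamate), 1 mol %), t-BuOOH, K2CO3, CH2Cl2, rt
Reagents that add atoms: tert-butyl hydroperoxide, CC(C)(C)OO
Why: Dirhodium-catalysed allylic C–H oxidation should convert the only allylic methylene (C8) into the enone carbonyl, the other allylic position (C5) being a methine wedged between two quaternary carbons, and the C9 centre next to the new carbonyl keeps its equatorial side chain.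

Step 10
Reactants: 15 (1S,4aR,6R,8aS)-5,5,8a-trimethyl-6-(TESO)-1-(TIPSOCH2)-4a,5,6,7,8,8a-hexahydronaphthalen-2(1H)-one
Product: 16 triethyl{[(2R,4aS,5S,8aR)-1,1,4a-trimethyl-6-methylidene-5-(TIPSOCH2)-1,2,3,4,4a,5,6,8a-octahydronaphthalen-2-yl]oxy}silane
Conditions: Ph3PCH3Br, KN(SiMe3)2, THF, 0 °C; then 15, 0 °C → rt
Reagents that add atoms: methyltriphenylphosphonium bromide, C[P+](c1ccccc1)(c1ccccc1)c1ccccc1.[Br-]
Why: Wittig methylenation of the only carbonyl group should give the exocyclic C8=C12 methylene conjugated with the ring alkene, and no stereocenter is formed.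

Step 11
Reactants: 16 triethyl{[(2R,4aS,5S,8aR)-1,1,4a-trimethyl-6-methylidene-5-(TIPSOCH2)-1,2,3,4,4a,5,6,8a-octahydronaphthalen-2-yl]oxy}silane
Product: 17 (2R,4aS,5S,8aR)-5-(hydroxymethyl)-1,1,4a-trimethyl-6-methylidene-1,2,3,4,4a,5,6,8a-octahydronaphthalen-2-ol
Conditions: Bu4NF, THF, rt → 45 °C
Reagents that add atoms: none
Why: Fluoride should cleave both silyl ethers (desilylation) without touching the transoid diene or any stereocenter.

Step 12
Reactants: 17 (2R,4aS,5S,8aR)-5-(hydroxymethyl)-1,1,4a-trimethyl-6-methylidene-1,2,3,4,4a,5,6,8a-octahydronaphthalen-2-ol; 18 umbelliferone (7-hydroxy-2H-chromen-2-one)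
Product: 19 7-{[(1S,4aR,6R,8aS)-6-hydroxy-5,5,8a-trimethyl-2-methylidene-1,2,4a,5,6,7,8,8a-octahydronaphthalen-1-yl]methoxy}-2H-chromen-2-one
Conditions: PPh3, DIAD, THF, 0 °C → rt
Reagents that add atoms: none
Why: Mitsunobu etherification with the acidic phenol should take place at the primary alcohol only, the axial secondary alcohol next to the gem-dimethyl group being too hindered to react, and the reacting carbon is a CH2 group so no stereocenter is involved.

**Compound list** (TBS = tert-butyldimethylsilyl, TIPS = tri(propan-2-yl)silyl, TES = triethylsilyl)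
1 | (S)-4-[(tert-butyldimethylsilyl)oxy]cyclohex-2-en-1-one | O=C1C=C[C@@H](O[Si](C)(C)C(C)(C)C)CC1 | starting material
2 | lithium (4S)-4-[(tert-butyldimethylsilyl)oxy]cyclohexa-1,5-dien-1-olate | [Li]OC1=CC[C@H](O[Si](C)(C)C(C)(C)C)C=C1 | intermediate
3 | (4S,6R)-4-[(tert-butyldimethylsilyl)oxy]-6-({[tri(propan-2-yl)silyl]oxy}methyl)cyclohex-2-en-1-one | O=C1C=C[C@@H](O[Si](C)(C)C(C)(C)C)C[C@@H]1CO[Si](C(C)C)(C(C)C)C(C)C | intermediate
4 | (4S,6R)-4-hydroxy-6-({[tri(propan-2-yl)silyl]oxy}methyl)cyclohex-2-en-1-one | O=C1C=C[C@@H](O)C[C@@H]1CO[Si](C(C)C)(C(C)C)C(C)C | intermediate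
5 | (1R,5R)-4-oxo-5-({[tri(propan-2-yl)silyl]oxy}methyl)cyclohex-2-en-1-yl 2-methylpropanoate | O=C1C=C[C@H](OC(=O)C(C)C)C[C@@H]1CO[Si](C(C)C)(C(C)C)C(C)C | intermediate
6 | (1R,5S)-4-methylidene-5-({[tri(propan-2-yl)silyl]oxy}methyl)cyclohex-2-en-1-yl 2-methylpropanoate | C=C1C=C[C@H](OC(=O)C(C)C)C[C@@H]1CO[Si](C(C)C)(C(C)C)C(C)C | intermediate
7 | trimethylsilyl ketene acetal of 6, trimethyl{[2-methyl-1-{[(1R,5S)-4-methylidene-5-({[tri(propan-2-yl)silyl]oxy}methyl)cyclohex-2-en-1-yl]oxy}prop-1-en-1-yl]oxy}silane | C=C1C=C[C@H](OC(O[Si](C)(C)C)=C(C)C)C[C@@H]1CO[Si](C(C)C)(C(C)C)C(C)C | intermediate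
8 | trimethylsilyl 2-methyl-2-[(1R,5S)-6-methylidene-5-({[tri(propan-2-yl)silyl]oxy}methyl)cyclohex-2-en-1-yl]propanoate | C1C=C[C@@H](C(C)(C)C(=O)O[Si](C)(C)C)C(=C)[C@H]1CO[Si](C(C)C)(C(C)C)C(C)C | intermediate
9 | 2-methyl-2-[(1R,5S)-6-methylidene-5-({[tri(propan-2-yl)silyl]oxy}methyl)cyclohex-2-en-1-yl]propanoic acid | C1C=C[C@@H](C(C)(C)C(=O)O)C(=C)[C@H]1CO[Si](C(C)C)(C(C)C)C(C)C | intermediate
10 | dilithium 4-methyl-4-[(1R,5S)-6-methylidene-5-({[tri(propan-2-yl)silyl]oxy}methyl)cyclohex-2-en-1-yl]pent-1-ene-3,3-diolate | C1C=C[C@@H](C(C)(C)C(O[Li])(O[Li])C=C)C(=C)[C@H]1CO[Si](C(C)C)(C(C)C)C(C)C | intermediate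
11 | 4-methyl-4-[(1R,5S)-6-methylidene-5-({[tri(propan-2-yl)silyl]oxy}methyl)cyclohex-2-en-1-yl]pent-1-en-3-one | C1C=C[C@@H](C(C)(C)C(=O)C=C)C(=C)[C@H]1CO[Si](C(C)C)(C(C)C)C(C)C | intermediate
12 | (4aS,5S,8aR)-1,1,4a-trimethyl-5-({[tri(propan-2-yl)silyl]oxy}methyl)-3,4,4a,5,6,8a-hexahydronaphthalen-2(1H)-one | C1C=C[C@H]2C(C)(C)C(=O)CC[C@]2(C)[C@H]1CO[Si](C(C)C)(C(C)C)C(C)C | intermediate
13 | lithium (2R,4aS,5S,8aR)-1,1,4a-trimethyl-5-({[tri(propan-2-yl)silyl]oxy}methyl)-1,2,3,4,4a,5,6,8a-octahydronaphthalen-2-olate | C1C=C[C@H]2C(C)(C)[C@H](O[Li])CC[C@]2(C)[C@H]1CO[Si](C(C)C)(C(C)C)C(C)C | intermediate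
14 | triethyl{[(2R,4aS,5S,8aR)-1,1,4a-trimethyl-5-({[tri(propan-2-yl)silyl]oxy}methyl)-1,2,3,4,4a,5,6,8a-octahydronaphthalen-2-yl]oxy}silane | C1C=C[C@H]2C(C)(C)[C@H](O[Si](CC)(CC)CC)CC[C@]2(C)[C@H]1CO[Si](C(C)C)(C(C)C)C(C)C | intermediate
15 | (1S,4aR,6R,8aS)-5,5,8a-trimethyl-6-[(triethylsilyl)oxy]-1-({[tri(propan-2-yl)silyl]oxy}methyl)-4a,5,6,7,8,8a-hexahydronaphthalen-2(1H)-one | O=C1C=C[C@H]2C(C)(C)[C@H](O[Si](CC)(CC)CC)CC[C@]2(C)[C@H]1CO[Si](C(C)C)(C(C)C)C(C)C | intermediate
16 | triethyl{[(2R,4aS,5S,8aR)-1,1,4a-trimethyl-6-methylidene-5-({[tri(propan-2-yl)silyl]oxy}methyl)-1,2,3,4,4a,5,6,8a-octahydronaphthalen-2-yl]oxy}silane | C=C1C=C[C@H]2C(C)(C)[C@H](O[Si](CC)(CC)CC)CC[C@]2(C)[C@H]1CO[Si](C(C)C)(C(C)C)C(C)C | intermediate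
17 | (2R,4aS,5S,8aR)-5-(hydroxymethyl)-1,1,4a-trimethyl-6-methylidene-1,2,3,4,4a,5,6,8a-octahydronaphthalen-2-ol | C=C1C=C[C@H]2C(C)(C)[C@H](O)CC[C@]2(C)[C@H]1CO | intermediate
18 | umbelliferone (7-hydroxy-2H-chromen-2-one) | Oc1ccc2ccc(=O)oc2c1 | starting material
19 | 7-{[(1S,4aR,6R,8aS)-6-hydroxy-5,5,8a-trimethyl-2-methylidene-1,2,4a,5,6,7,8,8a-octahydronaphthalen-1-yl]methoxy}-2H-chromen-2-one | C=C1C=C[C@H]2C(C)(C)[C@H](O)CC[C@]2(C)[C@H]1COc1ccc2ccc(=O)oc2c1 | target

**Totals and risks**
Total step count: 12. Longest linear sequence: 12 steps (from 1).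

Step 7 (key step). Hydrogen-atom transfer to the vinyl ketone, or a second hydrogen-atom transfer to the tertiary radical, may outrun the 6-endo closure (simple reduction); closure on the wrong face of C10 would give the cis-fused ring system. The fallback sets out from 11 and returns at 12. Anhydrous HBr (CH2Cl2, −78 °C) should add in the Markovnikov sense to the exocyclic methylene and, reversibly, to the vinyl ketone, giving 1-bromo-4-[(1S,5R)-6-bromo-6-methyl-5-(TIPSOCH2)cyclohex-2-en-1-yl]-4-methylpentan-3-one F1 (epimers at the C–Br ring carbon). Et3N (CH2Cl2, 0 °C) removes HBr from the β-bromo ketone only and should give the tertiary bromide 4-[(1S,5R)-6-bromo-6-methyl-5-(TIPSOCH2)cyclohex-2-en-1-yl]-4-methylpent-1-en-3-one F2. Bu3SnH with AIBN (benzene, 80 °C, slow addition, high dilution) abstracts bromine, and the same tertiary radical closes ring A in a tin-hydride chain cyclisation to 12. This takes radical generation away from a metal hydride that can also attack the enone, and the chain can be started at low temperature with Et3B/air to sharpen the face selectivity.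

Step 9. C–H abstraction may be unselective: attack at the C5 methine, trapping of the allyl radical at C6 (transposed 6-oxo-Δ7 enone) or over-oxidation. The fallback sets out from 14 and returns at 15. Catalytic SeO2 with t-BuOOH (CH2Cl2, rt) hydroxylates the allylic methylene by an ene reaction followed by a [2,3]-sigmatropic shift, which returns the double bond to C6=C7, and should give the allylic alcohol (1S,4aR,6R,8aS)-5,5,8a-trimethyl-6-(TESO)-1-(TIPSOCH2)-1,2,4a,5,6,7,8,8a-octahydronaphthalen-2-ol F3 (epimers at the carbinol carbon). MnO2 (CH2Cl2, rt) then oxidises the allylic alcohol to 15.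

Step 6. The gem-diolate may collapse early and take up a second organolithium (tertiary alcohol), and the liberated vinyl ketone may add nucleophiles or polymerise during the quench. The fallback sets out from 9 and returns at 11. (COCl)2 with catalytic DMF, then MeNH(OMe)·HCl and pyridine, should give the N-methoxy-N-methylamide N-methoxy-N,2-dimethyl-2-[(1R,5S)-6-methylidene-5-(TIPSOCH2)cyclohex-2-en-1-yl]propanamide F4 (Weinreb amide). CH2=CHMgBr (THF, 0 °C, cold acidic quench) adds once through the stable magnesium chelate and should give 11.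

Further compounds
F1 | step 7 | 1-bromo-4-[(1S,5R)-6-bromo-6-methyl-5-({[tri(propan-2-yl)silyl]oxy}methyl)cyclohex-2-en-1-yl]-4-methylpentan-3-one | C1C=C[C@@H](C(C)(C)C(=O)CCBr)C(C)(Br)[C@H]1CO[Si](C(C)C)(C(C)C)C(C)C
F2 | step 7 | 4-[(1S,5R)-6-bromo-6-methyl-5-({[tri(propan-2-yl)silyl]oxy}methyl)cyclohex-2-en-1-yl]-4-methylpent-1-en-3-one | C1C=C[C@@H](C(C)(C)C(=O)C=C)C(C)(Br)[C@H]1CO[Si](C(C)C)(C(C)C)C(C)C
F3 | step 9 | (1S,4aR,6R,8aS)-5,5,8a-trimethyl-6-[(triethylsilyl)oxy]-1-({[tri(propan-2-yl)silyl]oxy}methyl)-1,2,4a,5,6,7,8,8a-octahydronaphthalen-2-ol | OC1C=C[C@H]2C(C)(C)[C@H](O[Si](CC)(CC)CC)CC[C@]2(C)[C@H]1CO[Si](C(C)C)(C(C)C)C(C)C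
F4 | step 6 | N-methoxy-N,2-dimethyl-2-[(1R,5S)-6-methylidene-5-({[tri(propan-2-yl)silyl]oxy}methyl)cyclohex-2-en-1-yl]propanamide | C1C=C[C@@H](C(C)(C)C(=O)N(C)OC)C(=C)[C@H]1CO[Si](C(C)C)(C(C)C)C(C)C
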